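The plan cuts ring A of the naphthalene half at C3–C4 and C1–C2. Ring A carries C1–OH, C2–acetyl and C3–methyl on adjacent carbons, which is exactly the pattern delivered when a lithiated ortho-toluate on ring B (benzylic carbon = C4, ester carbon = C1) adds to (E)-pent-3-en-2-one and the new enolate closes onto the ester; one operation builds ring A with all three groups placed. The precursor is a biaryl whose ring B is a methyl 2-methoxy-6-methylbenzoate and whose ring C carries chlorine and a dioxolane-masked aldehyde. After aromatization, a Z-alkenyl arm is coupled on and a D-proline aldol closes ring D, setting C1′ and C2′.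

Key step: step 6

Assumptions and design notes
- Atom labels: the naphthalene half is C1–C8a (ring A = C1–C4 with C4a and C8a, ring B = C4a–C8a). The dihydronaphthalene half is C1′–C8a′ (ring C aromatic, ring D = C1′–C4′ with C4a′ and C8a′). The biaryl bond joins C7 and C7′.
- The target SMILES corresponds to (1′S,2′R), with the C1′ hydroxyl and the C2′ acetyl group trans on ring D.
- Ring C carries its future C1′ carbon as a dioxolane from the start, so the aldehyde never has to be made by reduction next to the ring A acetyl group.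
- Ring B carries bromine and ring C chlorine, so the ring B halide is methylated site-selectively and no statistical desymmetrization is needed.
- Both aryl methyl ethers are cleaved before the acid- and base-sensitive arm is attached.
- Compounds 1, 5, 7, 11, 17 and 20 are taken as purchased.

Step 1
Reactants: 1 4-chloro-1-iodo-2-methoxybenzene
Product: 3 6-chloro-3-iodo-2-methoxybenzaldehyde, via aryllithium 2 (not isolated)
Conditions: LiN(iPr)2 (1.1 equiv), THF, −78 °C, 1 h; DMF (2 equiv), −78 to −40 °C; AcOH, then H2O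
Reagents that add atoms: N,N-dimethylformamide, CN(C)C=O
Why: Directed ortho-metalation: the hydrogen flanked by OMe and Cl is the most acidic ring position and the only one ortho to the methoxy group, the amide base does not exchange the iodide, and DMF formylates the aryllithium to install the carbon that becomes C1′.

Step 2
Reactants: 3 6-chloro-3-iodo-2-methoxybenzaldehyde
Product: 4 2-(6-chloro-3-iodo-2-methoxyphenyl)-1,3-dioxolane
Conditions: ethylene glycol (5 equiv), p-TsOH·H2O (5 mol%), toluene, reflux, Dean–Stark trap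
Reagents that add atoms: ethylene glycol, OCCO
Why: Acid-catalysed acetalization driven by azeotropic removal of water masks the aldehyde as a dioxolane that tolerates the lithium amide, palladium and DDQ steps ahead.

Step 3
Reactants: 4 2-(6-chloro-3-iodo-2-methoxyphenyl)-1,3-dioxolane; 5 (4-bromo-2-methoxyphenyl)boronic acid
Product: 6 2-[3-(4-bromo-2-methoxyphenyl)-6-chloro-2-methoxyphenyl]-1,3-dioxolane
Conditions: Pd(PPh3)4 (3 mol%), Na2CO3 (2 M aq., 2 equiv), DME, 70 °C
Reagents that add atoms: none
Why: Suzuki–Miyaura coupling occurs only at the C–I bond because oxidative addition to an aryl iodide is far faster than to the aryl chloride of 4 or the aryl bromide of 5.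

Step 4
Reactants: 6 2-[3-(4-bromo-2-methoxyphenyl)-6-chloro-2-methoxyphenyl]-1,3-dioxolane; 7 methyl chloroformate
Product: 9 methyl 6-bromo-3-[4-chloro-3-(1,3-dioxolan-2-yl)-2-methoxyphenyl]-2-methoxybenzoate, via aryllithium 8 (not isolated)
Conditions: LiN(iPr)2 (1.2 equiv), THF, −78 °C, 45 min; cannulated into ClCO2Me (3 equiv), THF, −78 °C
Reagents that add atoms: none
Why: Directed ortho-metalation picks the only hydrogen flanked by OMe and Br (its counterpart on ring C is occupied by the dioxolane), and inverse addition to methyl chloroformate acylates the hindered aryllithium once.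

Step 5
Reactants: 9 methyl 6-bromo-3-[4-chloro-3-(1,3-dioxolan-2-yl)-2-methoxyphenyl]-2-methoxybenzoate
Product: 10 methyl 3-[4-chloro-3-(1,3-dioxolan-2-yl)-2-methoxyphenyl]-2-methoxy-6-methylbenzoate
Conditions: MeB(OH)2 (2 equiv), Pd(dppf)Cl2 (5 mol%), K2CO3 (3 equiv), 1,4-dioxane/H2O 10:1, 90 °C
Reagents that add atoms: methylboronic acid, CB(O)O
Why: Suzuki–Miyaura methylation with a bisphosphine-ligated palladium catalyst inserts into the ester-activated C–Br bond and not into the C–Cl bond of ring C, so the two rings are told apart by their halogens.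

Step 6
Reactants: 10 methyl 3-[4-chloro-3-(1,3-dioxolan-2-yl)-2-methoxyphenyl]-2-methoxy-6-methylbenzoate; 11 (E)-pent-3-en-2-one
Product: 14 1-{7-[4-chloro-3-(1,3-dioxolan-2-yl)-2-methoxyphenyl]-1-hydroxy-8-methoxy-3-methyl-3,4-dihydronaphthalen-2-yl}ethan-1-one (racemic at C3), via benzylic lithium species 12 (not isolated), via Michael adduct enolate 13 (not isolated)
Conditions: LiN(iPr)2 (1.3 equiv), THF, −78 °C, 30 min; 11 (1.5 equiv), −78 °C, 1 h, then to 0 °C; AcOH, then H2O
Reagents that add atoms: none
Why: LiN(iPr)2 removes a proton from the ring B methyl group, the only C–H acidified by the ortho ester, and the delocalized benzylic anion 12 adds to the β-carbon of 11 to form C3–C4. The ketone enolate 13 then attacks the neighbouring ester carbonyl through its α-carbon in a 6-exo-trig Claisen (Dieckmann-type) closure that forms C1–C2, closes ring A and expels methoxide, which deprotonates the product so that the stable β-diketonate drives the sequence forward. The closest known reaction type is the Staunton–Weinreb annulation of ortho-toluate anions with Michael acceptors. The only new stereocentre, C3, is formed without control as a racemate and is removed in step 7. The step needs benzylic rather than aryl deprotonation and conjugate addition rather than carbonyl addition or proton transfer from the enolizable enone; the flanking OMe and CH2 groups shield the ester from self-condensation, the soft anion at −78 °C favours 1,4-addition, and ring C offers no competing electrophile because its carbonyl carbon is an acetal and its chloride is inert to the amide base.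

Step 7
Reactants: 14 1-{7-[4-chloro-3-(1,3-dioxolan-2-yl)-2-methoxyphenyl]-1-hydroxy-8-methoxy-3-methyl-3,4-dihydronaphthalen-2-yl}ethan-1-one
Product: 15 1-{7-[4-chloro-3-(1,3-dioxolan-2-yl)-2-methoxyphenyl]-1-hydroxy-8-methoxy-3-methylnaphthalen-2-yl}ethan-1-one
Conditions: DDQ (1.2 equiv), toluene, 60 °C
Reagents that add atoms: none
Why: DDQ dehydrogenation (hydride abstraction from benzylic C4 of the enolized β-diketone, then loss of the C3 proton) aromatizes ring A to the hydrogen-bonded 2-acetyl-1-naphthol and removes the C3 stereocentre.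

Step 8
Reactants: 15 1-{7-[4-chloro-3-(1,3-dioxolan-2-yl)-2-methoxyphenyl]-1-hydroxy-8-methoxy-3-methylnaphthalen-2-yl}ethan-1-one
Product: 16 3-(7-acetyl-1,8-dihydroxy-6-methylnaphthalen-2-yl)-6-chloro-2-hydroxybenzaldehyde
Conditions: BBr3 (8 equiv), CH2Cl2, −78 to 0 °C; H2O/THF, rt
Reagents that add atoms: water, O
Why: Lewis-acid ether cleavage with BBr3 removes both methyl ethers (the C8 ether has no ortho carbonyl to assist a milder chelation-dependent reagent) and opens the dioxolane, so that aqueous work-up releases the aldehyde with the chloride and the acetyl group intact.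

Step 9
Reactants: 17 propyne
Product: 19 2-[(1Z)-2-bromoprop-1-en-1-yl]-4,4,5,5-tetramethyl-1,3,2-dioxaborolane, via dibromoborane 18 (not isolated)
Conditions: BBr3 (1.0 equiv), CH2Cl2, −78 °C; pinacol (1.1 equiv), −78 °C to rt
Reagents that add atoms: boron tribromide, BrB(Br)Br; pinacol, CC(C)(O)C(C)(C)O
Why: Bromoboration of a terminal alkyne is a syn addition that places boron on the terminal carbon and bromine on C2, and esterification with pinacol at low temperature locks the Z geometry in a stable boronate.

Step 10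
Reactants: 19 2-[(1Z)-2-bromoprop-1-en-1-yl]-4,4,5,5-tetramethyl-1,3,2-dioxaborolane; 20 2-(bromomethyl)-2-methyl-1,3-dioxolane
Product: 22 4,4,5,5-tetramethyl-2-[(1Z)-2-methyl-3-(2-methyl-1,3-dioxolan-2-yl)prop-1-en-1-yl]-1,3,2-dioxaborolane, via alkylzinc bromide 21 (not isolated)
Conditions: 20 (1.5 equiv), Zn dust, LiCl, THF, 50 °C; then 19, Pd(P(t-Bu)3)2 (2 mol%), THF, rt
Reagents that add atoms: none
Why: Negishi coupling at the alkenyl C–Br bond proceeds with retention of geometry and leaves the boronate untouched, and the zinc reagent has no β-hydrogen and carries the future acetyl group as a base-stable ketal.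

Step 11
Reactants: 16 3-(7-acetyl-1,8-dihydroxy-6-methylnaphthalen-2-yl)-6-chloro-2-hydroxybenzaldehyde; 22 4,4,5,5-tetramethyl-2-[(1Z)-2-methyl-3-(2-methyl-1,3-dioxolan-2-yl)prop-1-en-1-yl]-1,3,2-dioxaborolane
Product: 23 3-(7-acetyl-1,8-dihydroxy-6-methylnaphthalen-2-yl)-2-hydroxy-6-[(1Z)-2-methyl-3-(2-methyl-1,3-dioxolan-2-yl)prop-1-en-1-yl]benzaldehyde
Conditions: Pd(OAc)2 (5 mol%), SPhos (10 mol%), K3PO4 (5 equiv), THF/H2O 5:1, degassed, 60 °C
Reagents that add atoms: none
Why: Suzuki–Miyaura coupling with an electron-rich biarylphosphine activates the ortho-formyl aryl chloride in the presence of free phenols and transfers the alkenyl group with retention, while the ketal keeps the arm from base-induced aldol reactions.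

Step 12
Reactants: 23 3-(7-acetyl-1,8-dihydroxy-6-methylnaphthalen-2-yl)-2-hydroxy-6-[(1Z)-2-methyl-3-(2-methyl-1,3-dioxolan-2-yl)prop-1-en-1-yl]benzaldehyde
Product: 24 3-(7-acetyl-1,8-dihydroxy-6-methylnaphthalen-2-yl)-2-hydroxy-6-[(1Z)-2-methyl-4-oxopent-1-en-1-yl]benzaldehyde
Conditions: PPTS (0.2 equiv), THF/H2O 4:1, 45 °C; crude product taken on cold
Reagents that add atoms: water, O
Why: Mild acid-catalysed ketal hydrolysis frees the methyl ketone without touching the phenols, the aldehyde or the Z alkene.

Step 13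
Reactants: 24 3-(7-acetyl-1,8-dihydroxy-6-methylnaphthalen-2-yl)-2-hydroxy-6-[(1Z)-2-methyl-4-oxopent-1-en-1-yl]benzaldehyde
Product: 25 1-[(1S,2R)-7-(7-acetyl-1,8-dihydroxy-6-methylnaphthalen-2-yl)-1,8-dihydroxy-3-methyl-1,2-dihydronaphthalen-2-yl]ethan-1-one
Conditions: D-proline (30 mol%), DMF, 4 °C to rt; pH 7 buffer work-up
Reagents that add atoms: none
Why: Proline-catalysed intramolecular aldol reaction (6-enolexo aldolization), in which the dienamine formed at the CH2 group between ketone and alkene attacks the aldehyde through the acid-bridged chair of the Houk–List model with the aryl ring and C3′ gauche, so that the hydroxyl and acetyl groups end up trans and the D-catalyst is expected to give C1′ as S and C2′ as R, the mirror image of the sense L-proline shows with aryl aldehydes.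

Compound list
1 | 4-chloro-1-iodo-2-methoxybenzene | COc1cc(Cl)ccc1I | starting material
2 | (6-chloro-3-iodo-2-methoxyphenyl)lithium | [Li]c1c(OC)c(I)ccc1Cl | intermediate (not isolated)
3 | 6-chloro-3-iodo-2-methoxybenzaldehyde | O=Cc1c(OC)c(I)ccc1Cl | intermediate
4 | 2-(6-chloro-3-iodo-2-methoxyphenyl)-1,3-dioxolane | COc1c(I)ccc(Cl)c1C1OCCO1 | intermediate
5 | (4-bromo-2-methoxyphenyl)boronic acid | COc1cc(Br)ccc1B(O)O | starting material
6 | 2-[3-(4-bromo-2-methoxyphenyl)-6-chloro-2-methoxyphenyl]-1,3-dioxolane | COc1cc(Br)ccc1-c1ccc(Cl)c(C2OCCO2)c1OC | intermediate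
7 | methyl chloroformate | COC(=O)Cl | starting material
8 | {6-bromo-3-[4-chloro-3-(1,3-dioxolan-2-yl)-2-methoxyphenyl]-2-methoxyphenyl}lithium | [Li]c1c(Br)ccc(-c2ccc(Cl)c(C3OCCO3)c2OC)c1OC | intermediate (not isolated)
9 | methyl 6-bromo-3-[4-chloro-3-(1,3-dioxolan-2-yl)-2-methoxyphenyl]-2-methoxybenzoate | COC(=O)c1c(Br)ccc(-c2ccc(Cl)c(C3OCCO3)c2OC)c1OC | intermediate
10 | methyl 3-[4-chloro-3-(1,3-dioxolan-2-yl)-2-methoxyphenyl]-2-methoxy-6-methylbenzoate (key-step precursor) | COC(=O)c1c(C)ccc(-c2ccc(Cl)c(C3OCCO3)c2OC)c1OC | intermediate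
11 | (E)-pent-3-en-2-one | C/C=C/C(C)=O | starting material
12 | ({4-[4-chloro-3-(1,3-dioxolan-2-yl)-2-methoxyphenyl]-3-methoxy-2-(methoxycarbonyl)phenyl}methyl)lithium | [Li]Cc1ccc(-c2ccc(Cl)c(C3OCCO3)c2OC)c(OC)c1C(=O)OC | intermediate (not isolated)
13 | lithium enolate of methyl 3-[4-chloro-3-(1,3-dioxolan-2-yl)-2-methoxyphenyl]-2-methoxy-6-(2-methyl-4-oxopentyl)benzoate (racemic) | COC(=O)c1c(CC(C)C=C(C)O[Li])ccc(-c2ccc(Cl)c(C3OCCO3)c2OC)c1OC | intermediate (not isolated)
14 | 1-{7-[4-chloro-3-(1,3-dioxolan-2-yl)-2-methoxyphenyl]-1-hydroxy-8-methoxy-3-methyl-3,4-dihydronaphthalen-2-yl}ethan-1-one (racemic at C3, key-step product) | CC(=O)C1=C(O)c2c(OC)c(-c3ccc(Cl)c(C4OCCO4)c3OC)ccc2CC1C | intermediate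
15 | 1-{7-[4-chloro-3-(1,3-dioxolan-2-yl)-2-methoxyphenyl]-1-hydroxy-8-methoxy-3-methylnaphthalen-2-yl}ethan-1-one | CC(=O)c1c(C)cc2ccc(-c3ccc(Cl)c(C4OCCO4)c3OC)c(OC)c2c1O | intermediate
16 | 3-(7-acetyl-1,8-dihydroxy-6-methylnaphthalen-2-yl)-6-chloro-2-hydroxybenzaldehyde | CC(=O)c1c(C)cc2ccc(-c3ccc(Cl)c(C=O)c3O)c(O)c2c1O | intermediate
17 | propyne | CC#C | starting material
18 | [(1Z)-2-bromoprop-1-en-1-yl]dibromoborane | C/C(Br)=C/B(Br)Br | intermediate (not isolated)
19 | 2-[(1Z)-2-bromoprop-1-en-1-yl]-4,4,5,5-tetramethyl-1,3,2-dioxaborolane | C/C(Br)=C/B1OC(C)(C)C(C)(C)O1 | intermediate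
20 | 2-(bromomethyl)-2-methyl-1,3-dioxolane | CC1(CBr)OCCO1 | starting material
21 | [(2-methyl-1,3-dioxolan-2-yl)methyl]zinc bromide | CC1(C[Zn]Br)OCCO1 | intermediate (not isolated)
22 | 4,4,5,5-tetramethyl-2-[(1Z)-2-methyl-3-(2-methyl-1,3-dioxolan-2-yl)prop-1-en-1-yl]-1,3,2-dioxaborolane | CC1(C/C(C)=C\B2OC(C)(C)C(C)(C)O2)OCCO1 | intermediate
23 | 3-(7-acetyl-1,8-dihydroxy-6-methylnaphthalen-2-yl)-2-hydroxy-6-[(1Z)-2-methyl-3-(2-methyl-1,3-dioxolan-2-yl)prop-1-en-1-yl]benzaldehyde | CC(=O)c1c(C)cc2ccc(-c3ccc(/C=C(/C)CC4(C)OCCO4)c(C=O)c3O)c(O)c2c1O | intermediate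
24 | 3-(7-acetyl-1,8-dihydroxy-6-methylnaphthalen-2-yl)-2-hydroxy-6-[(1Z)-2-methyl-4-oxopent-1-en-1-yl]benzaldehyde | CC(=O)c1c(C)cc2ccc(-c3ccc(/C=C(/C)CC(C)=O)c(C=O)c3O)c(O)c2c1O | intermediate
25 | 1-[(1S,2R)-7-(7-acetyl-1,8-dihydroxy-6-methylnaphthalen-2-yl)-1,8-dihydroxy-3-methyl-1,2-dihydronaphthalen-2-yl]ethan-1-one | CC(=O)c1c(C)cc2ccc(-c3ccc4c(c3O)[C@@H](O)[C@H](C(C)=O)C(C)=C4)c(O)c2c1O | target

Total step count: 13. Longest linear sequence: 11 steps (steps 1–8, then 11–13, from compound 1); steps 9 and 10 form the side branch to the arm.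

Steps most likely to fail

Step 6. The benzylic anion may take a proton from the acidic methyl ketone of 11 and return 10, it may add to the carbonyl group, or the sequence may stall at the open Michael adduct. The fallback makes the anion less basic and builds the aromatization into the annulation. Compound 10 is lithiated (LiN(iPr)2, THF, −78 °C) and sulfenylated with diphenyl disulfide to methyl 3-[4-chloro-3-(1,3-dioxolan-2-yl)-2-methoxyphenyl]-2-methoxy-6-[(phenylsulfanyl)methyl]benzoate F1. Oxidation with mCPBA (1 equiv, CH2Cl2, −78 °C) gives the corresponding phenylsulfinylmethyl benzoate F2. Its sulfinyl-stabilized anion (LiN(iPr)2, THF, −78 °C) should add to 11 and close onto the ester as in the main route, giving the 4-phenylsulfinyl dihydronaphthalenone F3. On warming, F3 loses benzenesulfenic acid by syn elimination (Hauser-type sulfoxide annulation) and the route is rejoined at naphthol 15, bypassing 14 and step 7.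

Step 13. The aldol product may lose water under amine catalysis and aromatize ring D, and reversible aldolization or epimerization at C2′ may erode the stereochemical purity. The fallback sets out from 24 and closes the ring by soft enolization (MgBr2·OEt2, iPr2NEt, CH2Cl2, −20 °C; cold aqueous citric acid quench). The chelated magnesium aldolate should hold the product against elimination and retro-aldol cleavage until the quench. This should give mainly the racemic trans aldol, that is 25 together with its (1R,2S)-enantiomer F4. Preparative chromatography on a chiral stationary phase then separates the two and returns 25.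

Step 10. Zinc insertion into the neopentyl-type bromide may be sluggish, and the organometallic intermediates may lose alkoxide by β-elimination. The fallback sets out from 19 and uses a Kosugi–Migita coupling with acetonyltributylstannane (Bu3SnCH2C(O)CH3, PdCl2(P(o-tol)3)2, toluene, 90 °C), which needs no base and should leave the boronate alone. It gives (4Z)-4-methyl-5-(4,4,5,5-tetramethyl-1,3,2-dioxaborolan-2-yl)pent-4-en-2-one F5. Ketalization under non-isomerizing conditions (1,2-bis(trimethylsilyloxy)ethane, catalytic TMSOTf, CH2Cl2, −78 °C) then rejoins the route at 22.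

Further compounds
F1 | step 6 | methyl 3-[4-chloro-3-(1,3-dioxolan-2-yl)-2-methoxyphenyl]-2-methoxy-6-[(phenylsulfanyl)methyl]benzoate | COC(=O)c1c(CSc2ccccc2)ccc(-c2ccc(Cl)c(C3OCCO3)c2OC)c1OC
F2 | step 6 | methyl 3-[4-chloro-3-(1,3-dioxolan-2-yl)-2-methoxyphenyl]-2-methoxy-6-[(phenylsulfinyl)methyl]benzoate (racemic at sulfur) | COC(=O)c1c(CS(=O)c2ccccc2)ccc(-c2ccc(Cl)c(C3OCCO3)c2OC)c1OC
F3 | step 6 | 1-{7-[4-chloro-3-(1,3-dioxolan-2-yl)-2-methoxyphenyl]-1-hydroxy-8-methoxy-3-methyl-4-(phenylsulfinyl)-3,4-dihydronaphthalen-2-yl}ethan-1-one (stereoisomer mixture, not isolated) | CC(=O)C1=C(O)c2c(OC)c(-c3ccc(Cl)c(C4OCCO4)c3OC)ccc2C(S(=O)c2ccccc2)C1C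
F4 | step 13 | 1-[(1R,2S)-7-(7-acetyl-1,8-dihydroxy-6-methylnaphthalen-2-yl)-1,8-dihydroxy-3-methyl-1,2-dihydronaphthalen-2-yl]ethan-1-one | CC(=O)c1c(C)cc2ccc(-c3ccc4c(c3O)[C@H](O)[C@@H](C(C)=O)C(C)=C4)c(O)c2c1O
F5 | step 10 | (4Z)-4-methyl-5-(4,4,5,5-tetramethyl-1,3,2-dioxaborolan-2-yl)pent-4-en-2-one | CC(=O)C/C(C)=C\B1OC(C)(C)C(C)(C)O1
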